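**Retrosynthetic overview**

- Numbering: ring A is the pentylresorcinol ring (C1 ether oxygen, C2 pentyl, C3 H, C4 OH, C5 H, C6 OH). Ring B is the benzoate ring (C1 CO2Me, C2 ether oxygen, C4 OMe, C6 pentanoyl).
- Feature exploited: the ring A oxygens at C4 and C6 are meta across a bare C5, and C6–OH is followed by C1(OAr)–C2(pentyl)–C3(H). This is the pattern a vinylketene (C6, C3, C2, C1) and an ynol ether (C5, C4) leave in a Danheiser benzannulation.
- Disconnections: first the C4 O–Si bond. Then ring A bonds C5–C6, C3–C4 and C1–C6, back to a 4-aryloxy-3-pentylcyclobutenone and (triisopropylsilyloxy)acetylene. Then the ether O–C1 bond, made while C1 is still sp3, back to the ring B phenol and 4-chloro-3-pentylcyclobutenone (hept-1-yne plus dichloroketene).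
- Ring B phenol: from 3,5-dimethoxybenzaldehyde by butyl addition, ortho-bromination, carboxylation to a 3-butylphthalide, oxidative lactone opening, esterification and chelation-controlled demethylation.
- Order of rings: ring B is bought as the arene. A transient lactone is closed in step 3 and opened in step 4, the four-membered ring is made in step 7, and ring A is formed last in step 12.

Key step: step 12

Remark: the target has no stereocentre. All chiral intermediates are racemic, and their centres vanish by oxidation or aromatisation.

**Route**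

Step 1
Reactants: 1 3,5-dimethoxybenzaldehyde; 2 n-butylmagnesium chloride
Product: 3 (±)-1-(3,5-dimethoxyphenyl)pentan-1-ol
Conditions: n-BuMgCl, THF, 0 °C; aq NH4Cl
Reagents that add atoms: n-butylmagnesium chloride (2), CCCC[Mg]Cl
Why: Grignard addition to the non-enolisable aldehyde installs the remaining four carbons of the later pentanoyl chain, and the racemic carbinol centre is oxidised away in step 4.

Step 2
Reactants: 3 (±)-1-(3,5-dimethoxyphenyl)pentan-1-ol
Product: 4 (±)-1-(2-bromo-3,5-dimethoxyphenyl)pentan-1-ol
Conditions: NBS (1.0 equiv), MeCN, 0 °C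
Reagents that add atoms: N-bromosuccinimide, O=C1CCC(=O)N1Br
Why: Electrophilic aromatic bromination with NBS in a polar solvent goes para to one methoxy group and ortho to the other, next to the carbinol, because the site between the two methoxy groups is more crowded, as is established for 3,5-dimethoxybenzyl alcohols.

Step 3
Reactants: 4 (±)-1-(2-bromo-3,5-dimethoxyphenyl)pentan-1-ol
Product: 7 (±)-3-butyl-5,7-dimethoxy-2-benzofuran-1(3H)-one, via aryllithium alkoxide 5 (not isolated), via hydroxy acid 6 (not isolated)
Conditions: n-BuLi (2.2 equiv), THF, −78 °C; CO2; 2 M HCl, rt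
Reagents that add atoms: carbon dioxide, O=C=O
Why: Deprotonation and bromine–lithium exchange give 5, carboxylation places the future C1 carbon of ring B, and acid closes 6 to the five-membered lactone (halogen–metal exchange, carboxylation, lactonisation).

Step 4
Reactants: 7 (±)-3-butyl-5,7-dimethoxy-2-benzofuran-1(3H)-one
Product: 9 2,4-dimethoxy-6-pentanoylbenzoic acid, via sodium hydroxy carboxylate 8 (not isolated)
Conditions: NaOH, H2O–t-BuOH, reflux; KMnO4 (0.7 equiv), 0 °C to rt; HCl to pH 2
Reagents that add atoms: sodium hydroxide, [Na+].[OH-]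
Why: Saponification holds the lactone open as carboxylate 8, which cannot relactonise in base, and alkaline permanganate oxidises its secondary benzylic alcohol to the aryl ketone (the known conversion of 3-alkylphthalides into 2-acylbenzoic acids).

Step 5
Reactants: 9 2,4-dimethoxy-6-pentanoylbenzoic acid
Product: 10 methyl 2,4-dimethoxy-6-pentanoylbenzoate
Conditions: MeI, K2CO3, DMF, rt
Reagents that add atoms: iodomethane, CI
Why: SN2 alkylation of the carboxylate gives the open-chain keto ester rather than the cyclic pseudo ester favoured by acid-catalysed esterification, and K2CO3 at room temperature is too weak to condense the ketone enolate onto the ester.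

Step 6
Reactants: 10 methyl 2,4-dimethoxy-6-pentanoylbenzoate
Product: 11 methyl 2-hydroxy-4-methoxy-6-pentanoylbenzoate
Conditions: BCl3 (2.5 equiv), CH2Cl2, −78 to 0 °C; H2O
Reagents that add atoms: none
Why: BCl3 chelates between the ester carbonyl oxygen and the ortho methoxy oxygen and cleaves only that methyl ether (chelation-controlled ortho-demethylation), since the C4 methoxy group has no neighbouring carbonyl group and the ketone has no ortho methoxy group.

Step 7
Reactants: 12 hept-1-yne; 13 trichloroacetyl chloride
Product: 15 4,4-dichloro-3-pentylcyclobut-2-en-1-one, via dichloroketene 14 (not isolated)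
Conditions: Zn–Cu couple, Et2O–DME, rt
Reagents that add atoms: trichloroacetyl chloride (13), O=C(Cl)C(Cl)(Cl)Cl
Why: Zinc dechlorinates 13 to ketene 14, which adds to the alkyne in a [2+2] cycloaddition with the terminal carbon bonding to the ketene carbonyl carbon, so the pentyl group ends next to CCl2, while DME binds ZnCl2 and suppresses allylic chloride migration.

Step 8
Reactants: 15 4,4-dichloro-3-pentylcyclobut-2-en-1-one
Product: 16 (±)-4-chloro-3-pentylcyclobut-2-en-1-one
Conditions: Zn dust (1.0 equiv), AcOH, TMEDA, EtOH, 0 °C, stopped at consumption of 15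
Reagents that add atoms: none
Why: Reductive dechlorination of an α,α-dichloro ketone removes the first chlorine faster than the second, and this buffered medium must protonate at C4, because it is known to carry such dichlorides through to the chlorine-free cyclobutenones, a path closed if protonation at C2 produced a vinylic chloride that zinc cannot remove; limiting zinc and low temperature should therefore stop the reaction at one chlorine.

Step 9
Reactants: 11 methyl 2-hydroxy-4-methoxy-6-pentanoylbenzoate; 16 (±)-4-chloro-3-pentylcyclobut-2-en-1-one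
Product: 17 (±)-methyl 4-methoxy-2-[(4-oxo-2-pentylcyclobut-2-en-1-yl)oxy]-6-pentanoylbenzoate
Conditions: Cs2CO3 (1.1 equiv), dry DMF, 0 °C to rt; product kept cold and used promptly
Reagents that add atoms: none
Why: Proposed new method: displacement of chloride from C4 of a 4-chlorocyclobutenone by an oxygen nucleophile has no direct counterpart, but the C4–Cl bond is both α to the carbonyl group and allylic, so its σ* orbital is lowered for SN2 attack by the soft, weakly basic salicylate-type phenoxide; enolisation at C4 would create an antiaromatic cyclobutadienolate, which shuts off elimination and Favorskii-type pathways, addition of phenoxide to the carbonyl carbon is reversible, and direct attack at C4 and allylic attack at C2 (SN2') converge on the same constitution because C2 and C4 are both CH groups flanked by the carbonyl carbon and the pentyl-bearing carbon; the closest known reactions are the Williamson alkylation of phenoxides with α-halo ketones and allylic halides and the Stille coupling of 4-chlorocyclobutenones at the same C–Cl bond; the new stereocentre is racemic and is erased in step 12.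

Step 10
Reactants: 18 ethynyltrimethylsilane; 19 triisopropylsilyl trifluoromethanesulfonate
Product: 22 triisopropyl{[(trimethylsilyl)ethynyl]oxy}silane, via lithium acetylide 20 (not isolated), via lithium silylynolate 21 (not isolated)
Conditions: n-BuLi, THF, −78 °C; t-BuOOLi (from t-BuOOH and LiN(SiMe3)2), −78 to 0 °C; 19, −78 to 0 °C
Reagents that add atoms: tert-butyl hydroperoxide, CC(C)(C)OO; triisopropylsilyl trifluoromethanesulfonate (19), CC(C)[Si](OS(=O)(=O)C(F)(F)F)(C(C)C)C(C)C
Why: The acetylide attacks the peroxide oxygen and expels tert-butoxide (the established oxidation of lithium acetylides to ynolates), and the bulky, hard silyl triflate then silylates the ynolate on oxygen because the carbon terminus already carries SiMe3 and is blocked.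

Step 11
Reactants: 22 triisopropyl{[(trimethylsilyl)ethynyl]oxy}silane
Product: 23 (triisopropylsilyloxy)acetylene
Conditions: K2CO3 (0.1 equiv), MeOH, 0 °C, short contact; pentane extraction, distillation under reduced pressure
Reagents that add atoms: none
Why: Methoxide attacks the unhindered SiMe3 group on carbon far faster than the shielded Si(i-Pr)3 group on oxygen and methanol protonates the alkynyl anion (the standard protiodesilylation of alkynylsilanes, also used on silyl-capped ynol ethers and ynamides), while the electron-rich triple bond resists base-catalysed addition of methanol.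

Step 12
Reactants: 17 (±)-methyl 4-methoxy-2-[(4-oxo-2-pentylcyclobut-2-en-1-yl)oxy]-6-pentanoylbenzoate; 23 (triisopropylsilyloxy)acetylene
Product: 28 methyl 2-[2-hydroxy-6-pentyl-4-(triisopropylsilyloxy)phenoxy]-4-methoxy-6-pentanoylbenzoate, via vinylketene 24 (not isolated), via alkenylcyclobutenone 25 (not isolated), via dienylketene 26 (not isolated), via cyclohexadienone 27 (not isolated)
Conditions: 23 (2 equiv), toluene, argon, sealed tube, 80 °C then 110 °C
Reagents that add atoms: none
Why: Heating cleaves the C(=O)–CH(OAr) bond of 17 by conrotatory four-electron electrocyclic opening, the aryloxy donor rotating outward, to give the (E)-vinylketene 24 in which ring B is held away from the ketene carbon. The polarised alkyne 23 adds across the ketene C=C in a [2+2] cycloaddition, its terminal CH bonding to the ketene carbonyl carbon (ring A C5–C6) and its oxygen-bearing carbon to the ketene α-carbon (ring A C3–C4), to give 25. A second, reversible four-electron opening gives dienylketene 26, and ring A is closed by disrotatory six-electron electrocyclization between the aryloxy-bearing terminus and the ketene carbon (ring A C1–C6), after which enolisation of dienone 27 gives phenol 28. This is the Danheiser benzannulation of a cyclobutenone with a silyl ynol ether, a reaction known to give resorcinol monosilyl ethers. The stereocentres of 17, 25 and 27 are racemic and disappear on aromatisation, so no stereocontrol is needed. The one selectivity required is the regiochemistry of the [2+2] step, secured by the oxygen lone pair of 23, which makes the terminal carbon the nucleophile and so places OSi(i-Pr)3 meta to the new C6 hydroxyl with C5–H between them, while the neutral thermal medium leaves the ester, the enolisable ketone and the methyl ether of ring B untouched.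

Step 13
Reactants: 28 methyl 2-[2-hydroxy-6-pentyl-4-(triisopropylsilyloxy)phenoxy]-4-methoxy-6-pentanoylbenzoate
Product: 29 methyl 2-(2,4-dihydroxy-6-pentylphenoxy)-4-methoxy-6-pentanoylbenzoate (target)
Conditions: Bu4NF, AcOH (1 equiv each), THF, 0 °C
Reagents that add atoms: none
Why: Fluoride cleaves the aryl silyl ether, and the acetic acid buffer keeps the ring A phenols protonated, so that attack on the neighbouring methyl ester, aryl migration (Smiles rearrangement) and enolate condensation within ring B cannot start.

**Compound list**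

1 | 3,5-dimethoxybenzaldehyde | COc1cc(OC)cc(C=O)c1 | starting material
2 | n-butylmagnesium chloride | CCCC[Mg]Cl | starting material
3 | (±)-1-(3,5-dimethoxyphenyl)pentan-1-ol | CCCCC(O)c1cc(OC)cc(OC)c1 | intermediate
4 | (±)-1-(2-bromo-3,5-dimethoxyphenyl)pentan-1-ol | CCCCC(O)c1cc(OC)cc(OC)c1Br | intermediate
5 | lithium 1-(2-lithio-3,5-dimethoxyphenyl)pentan-1-olate (aryllithium alkoxide) | CCCCC(O[Li])c1cc(OC)cc(OC)c1[Li] | intermediate
6 | (±)-2-(1-hydroxypentyl)-4,6-dimethoxybenzoic acid | CCCCC(O)c1cc(OC)cc(OC)c1C(=O)O | intermediate
7 | (±)-3-butyl-5,7-dimethoxy-2-benzofuran-1(3H)-one (3-butyl-5,7-dimethoxyphthalide) | CCCCC1OC(=O)c2c(OC)cc(OC)cc21 | intermediate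
8 | sodium (±)-2-(1-hydroxypentyl)-4,6-dimethoxybenzoate | CCCCC(O)c1cc(OC)cc(OC)c1C(=O)[O-].[Na+] | intermediate
9 | 2,4-dimethoxy-6-pentanoylbenzoic acid | CCCCC(=O)c1cc(OC)cc(OC)c1C(=O)O | intermediate
10 | methyl 2,4-dimethoxy-6-pentanoylbenzoate | CCCCC(=O)c1cc(OC)cc(OC)c1C(=O)OC | intermediate
11 | methyl 2-hydroxy-4-methoxy-6-pentanoylbenzoate | CCCCC(=O)c1cc(OC)cc(O)c1C(=O)OC | intermediate
12 | hept-1-yne | CCCCCC#C | starting material
13 | trichloroacetyl chloride | O=C(Cl)C(Cl)(Cl)Cl | starting material
14 | dichloroketene | O=C=C(Cl)Cl | intermediate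
15 | 4,4-dichloro-3-pentylcyclobut-2-en-1-one | CCCCCC1=CC(=O)C1(Cl)Cl | intermediate
16 | (±)-4-chloro-3-pentylcyclobut-2-en-1-one | CCCCCC1=CC(=O)C1Cl | intermediate
17 | (±)-methyl 4-methoxy-2-[(4-oxo-2-pentylcyclobut-2-en-1-yl)oxy]-6-pentanoylbenzoate | CCCCCC1=CC(=O)C1Oc1cc(OC)cc(C(=O)CCCC)c1C(=O)OC | intermediate
18 | ethynyltrimethylsilane | C#C[Si](C)(C)C | starting material
19 | triisopropylsilyl trifluoromethanesulfonate | CC(C)[Si](OS(=O)(=O)C(F)(F)F)(C(C)C)C(C)C | starting material
20 | lithium (trimethylsilyl)acetylide | C[Si](C)(C)C#C[Li] | intermediate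
21 | lithium 2-(trimethylsilyl)ethynolate | C[Si](C)(C)C#CO[Li] | intermediate
22 | triisopropyl{[(trimethylsilyl)ethynyl]oxy}silane | C[Si](C)(C)C#CO[Si](C(C)C)(C(C)C)C(C)C | intermediate
23 | (triisopropylsilyloxy)acetylene | C#CO[Si](C(C)C)(C(C)C)C(C)C | intermediate
24 | methyl 4-methoxy-2-{[(1E)-4-oxo-2-pentylbuta-1,3-dien-1-yl]oxy}-6-pentanoylbenzoate (vinylketene) | O=C=C/C(CCCCC)=C/Oc1cc(OC)cc(C(=O)CCCC)c1C(=O)OC | intermediate
25 | (±)-methyl 4-methoxy-2-({(1E)-2-[4-oxo-2-(triisopropylsilyloxy)cyclobut-2-en-1-yl]hept-1-en-1-yl}oxy)-6-pentanoylbenzoate | O=C1C=C(O[Si](C(C)C)(C(C)C)C(C)C)C1/C(CCCCC)=C/Oc1cc(OC)cc(C(=O)CCCC)c1C(=O)OC | intermediate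
26 | methyl 4-methoxy-2-{[(1E,3E)-6-oxo-2-pentyl-4-(triisopropylsilyloxy)hexa-1,3,5-trien-1-yl]oxy}-6-pentanoylbenzoate (dienylketene) | O=C=C/C(O[Si](C(C)C)(C(C)C)C(C)C)=C\C(CCCCC)=C\Oc1cc(OC)cc(C(=O)CCCC)c1C(=O)OC | intermediate
27 | (±)-methyl 4-methoxy-2-{[6-oxo-2-pentyl-4-(triisopropylsilyloxy)cyclohexa-2,4-dien-1-yl]oxy}-6-pentanoylbenzoate | CCCCCC1=CC(O[Si](C(C)C)(C(C)C)C(C)C)=CC(=O)C1Oc1cc(OC)cc(C(=O)CCCC)c1C(=O)OC | intermediate
28 | methyl 2-[2-hydroxy-6-pentyl-4-(triisopropylsilyloxy)phenoxy]-4-methoxy-6-pentanoylbenzoate | CCCCCc1cc(O[Si](C(C)C)(C(C)C)C(C)C)cc(O)c1Oc1cc(OC)cc(C(=O)CCCC)c1C(=O)OC | intermediate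
29 | methyl 2-(2,4-dihydroxy-6-pentylphenoxy)-4-methoxy-6-pentanoylbenzoate | CCCCCc1cc(O)cc(O)c1Oc1cc(OC)cc(C(=O)CCCC)c1C(=O)OC | target

**Step count**

- Total step count: 13
- Longest linear sequence: 9 (steps 1–6, 9, 12, 13)

**Steps most likely to fail**

**Step 9 (Proposed new method).** The phenoxide may attack the carbonyl carbon, followed by strain-driven cleavage of the four-membered ring. Premature electrocyclic opening may also let free phenol capture the ketene. Either process could outrun substitution at C4.

The fallback sets out from 11 and 12 and returns at 17. It makes the O–C(sp3) bond by an ordinary alkylation and then builds the four-membered ring around it.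
- Phenol 11 is alkylated with 2-chloro-N,N-dimethylacetamide (K2CO3, DMF) to methyl 2-[2-(dimethylamino)-2-oxoethoxy]-4-methoxy-6-pentanoylbenzoate F1.
- Tf2O and 2,4,6-collidine in 1,2-dichloroethane turn the amide into the aryloxy keteniminium triflate F2 in the presence of hept-1-yne 12.
- The known keteniminium–alkyne [2+2] cycloaddition follows. The terminal alkyne carbon bonds to the central iminium carbon, which gives the cyclobuteniminium triflate F3.
- Aqueous NaHCO3 hydrolyses F3 to 17.

This detour also makes steps 7 and 8 unnecessary.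

**Step 12 (key step).** The terminal silyl ynol ether may isomerise by a 1,3-shift of silicon from oxygen to carbon. The freshly formed phenol may also be acylated by unconsumed vinylketene. Either process could outrun the [2+2] capture.

The fallback gives up the annulation and forms the diaryl ether by arylation. It sets out from 11 and returns at 29.
- Commercial olivetol (5-pentylresorcinol) is benzylated (BnBr, K2CO3, DMF) to 1,3-bis(benzyloxy)-5-pentylbenzene F4.
- F4 is iodinated para to one benzyloxy group (N-iodosuccinimide, MeCN) to 1,5-bis(benzyloxy)-2-iodo-3-pentylbenzene F5.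
- F5 is coupled with 11 in an Ullmann ether synthesis (CuI, picolinic acid, K3PO4, DMSO, 90 °C) to methyl 2-[2,4-bis(benzyloxy)-6-pentylphenoxy]-4-methoxy-6-pentanoylbenzoate F6.
- Hydrogenolysis (H2, Pd/C, EtOAc) gives 29.

**Step 11.** Methoxide may cleave the O–Si bond (loss of the ynol protecting group), and the volatile terminal alkyne may be lost on isolation.

The fallback moves the C–Si cleavage from the alkyne to the arene. It sets out from 22 (with 17) and returns at 28.
- Heating 17 with 22 in toluene should give the same cascade, with SiMe3 ending at ring A C5. The β-silicon effect reinforces the regiochemistry. The product is methyl 2-[2-hydroxy-6-pentyl-4-(triisopropylsilyloxy)-3-(trimethylsilyl)phenoxy]-4-methoxy-6-pentanoylbenzoate F7.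
- Brief treatment with CF3CO2H in CH2Cl2 at 0 °C removes the aryl silane by ipso-protodesilylation. The silylated carbon lies ortho to two oxygens, so this should be fast. The product is 28.

**Further compounds**

F1 | step 9 | methyl 2-[2-(dimethylamino)-2-oxoethoxy]-4-methoxy-6-pentanoylbenzoate | CCCCC(=O)c1cc(OC)cc(OCC(=O)N(C)C)c1C(=O)OC
F2 | step 9 | N-{2-[5-methoxy-2-(methoxycarbonyl)-3-pentanoylphenoxy]ethenylidene}-N-methylmethanaminium trifluoromethanesulfonate (keteniminium triflate) | CCCCC(=O)c1cc(OC)cc(OC=C=[N+](C)C)c1C(=O)OC.[O-]S(=O)(=O)C(F)(F)F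
F3 | step 9 | (±)-N-{4-[5-methoxy-2-(methoxycarbonyl)-3-pentanoylphenoxy]-3-pentylcyclobut-2-en-1-ylidene}-N-methylmethanaminium trifluoromethanesulfonate (cyclobuteniminium triflate) | CCCCCC1=CC(=[N+](C)C)C1Oc1cc(OC)cc(C(=O)CCCC)c1C(=O)OC.[O-]S(=O)(=O)C(F)(F)F
F4 | step 12 | 1,3-bis(benzyloxy)-5-pentylbenzene | CCCCCc1cc(OCc2ccccc2)cc(OCc2ccccc2)c1
F5 | step 12 | 1,5-bis(benzyloxy)-2-iodo-3-pentylbenzene | CCCCCc1cc(OCc2ccccc2)cc(OCc2ccccc2)c1I
F6 | step 12 | methyl 2-[2,4-bis(benzyloxy)-6-pentylphenoxy]-4-methoxy-6-pentanoylbenzoate | CCCCCc1cc(OCc2ccccc2)cc(OCc2ccccc2)c1Oc1cc(OC)cc(C(=O)CCCC)c1C(=O)OC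
F7 | step 11 | methyl 2-[2-hydroxy-6-pentyl-4-(triisopropylsilyloxy)-3-(trimethylsilyl)phenoxy]-4-methoxy-6-pentanoylbenzoate | CCCCCc1cc(O[Si](C(C)C)(C(C)C)C(C)C)c([Si](C)(C)C)c(O)c1Oc1cc(OC)cc(C(=O)CCCC)c1C(=O)OC
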